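The data are simulated from invented constants, and the scatter is random.

Every exchange takes one incoming ligand out of the flask and puts one leaving ligand in, so the ligand spent always equals the leaving ligand gained. I keep that ledger for the flasks below.

| flask | starting complex | incoming ligand | leaving ligand | remark | time |
|---|---|---|---|---|---|
| dusk | 0.12 M | 0.20 M | 0.10 M | run made earlier |  |
| midnight | 0.12 M | 0.15 M | 0.10 M | run made earlier |  |
| gamma | 0.12 M | 0.300 M | 0.100 M |  | 3.0 min |
| beta | 0.20 M | 0.300 M | 0.100 M |  | 3.0 min |
| epsilon | 0.30 M | 0.300 M | 0.100 M |  | 3.0 min |
| eta | 0.50 M | 0.300 M | 0.100 M |  | 3.0 min |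
| delta | 0.60 M | 0.300 M | 0.100 M |  | 3.0 min |

| run | time / s | complex with two exchanged / % | starting complex / % |
|---|---|---|---|
| dusk | 10.0 | 0.4 | 92.2 |
| dusk | 20.0 | 2.0 | 85.5 |
| dusk | 25.0 | 2.4 | 81.8 |
| dusk | 40.0 | 5.1 | 74.0 |
| dusk | 50.0 | 6.6 | 68.9 |
| dusk | 60.0 | 8.2 | 64.9 |
| midnight | 10.0 | 0 | 93.7 |
| midnight | 12.0 | 0.2 | 92.8 |
| midnight | 20.0 | 1.3 | 88.5 |
| midnight | 25.0 | 1.4 | 86.3 |
| midnight | 40.0 | 3.0 | 79.5 |
| midnight | 60.0 | 5.5 | 72.2 |

(scatter of a reading: 0.3 percentage points)

- what was read earlier has a scatter of 0.3 percentage points, one standard deviation
- "hardly changes" means that all values lie within two and a half points (for a concentration: within two and a half percent of the largest)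

- [complex with two exchanged] at the end for gamma, beta, epsilon, eta, delta, in this order
- the course of these numbers from the first flask to the last (rises, then falls / rises all the way / falls all the way / falls, then rises / hardly changes)

The ledger has two entries: one ligand for each starting complex lost, and a second for each complex that goes on to two exchanged. Paying both in full costs 0.240 M in gamma, less than the 0.300 M charged. In delta it costs 1.20 M, more than that charge, so in delta incoming ligand is the limiting reagent.

The rate of spending comes from the dusk run. I call the time integral of [incoming ligand] the exposure. With ligand held at its charge, the logarithm of charged over remaining starting complex at 60.0 s gives 0.0360 L mol⁻¹ s⁻¹. But the ledger, entered from these two readings, books 0.0520 M spent by then. So I put back the mean of charge and end value, 0.174 M, and go round again. That gives 0.0414 L mol⁻¹ s⁻¹, higher than the first answer. This is the first-exchange constant, the logarithm of charged over remaining starting complex per unit of exposure. The midnight run, with a different ligand charge, gives 0.0418 L mol⁻¹ s⁻¹ as a reading.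

For gamma I go round the same way. With ligand held at its charge, I reckon that 10.7% of the starting complex remains after 3.0 min. I assume 1.50 ligands per complex lost, which books 0.161 M spent. The mean ligand is then 0.220 M, and I reckon that 19.5% remains.

My reckoning stops at the starting complex. The row is the forecast's: 0.062 M, 0.078 M, 0.082 M, 0.071 M, 0.063 M, a course that rises, then falls. In its letters L is incoming ligand, A starting complex and B the complex with one exchanged: “With more complex, L runs out and A competes for it, leaving mostly B”.

The flasks give 0.0369 M, 0.0465 M, 0.0478 M, 0.0398 M, 0.0357 M, a course that rises, then falls.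

    starting complex + incoming ligand → leaving ligand + complex with one exchanged (k = 0.0420 L mol⁻¹ s⁻¹)
    complex with one exchanged + incoming ligand → leaving ligand + complex with two exchanged (k = 0.0740 L mol⁻¹ s⁻¹)
    complex with two exchanged ⇌ isomer of the product (K = 1.20, k = 0.0170 s⁻¹)

Beside 30.7% of complex with two exchanged, gamma holds 27.2% of isomer of the product at 3.00 min, both in percent of the starting complex charged. Simpson's weighting of gamma's ligand at the start, at 1.50 min and at the end gives its exposure, and the first-exchange constant then leaves 22.7% of the starting complex, where 22.2% stood. Beta, reckoned the same way, leaves 31.8%, where 31.3% stood.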